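A small charge of free catalyst, 0.50 mM against 10 mM of each mirror-image substrate, turns left-handed substrate into product, and we ask how far right-handed substrate can get ahead.

| flask | left-handed substrate | right-handed substrate | partner | protic impurity | free catalyst | remark | time |
|---|---|---|---|---|---|---|---|
| grey | 10 mM | 10 mM | 15 mM | 1 mM | 0.25 mM | run made earlier |  |
| blue | 10 mM | 10 mM | 15 mM | 1 mM | 0.38 mM | run made earlier |  |
| flask | 10 mM | 10 mM | 15.0 mM | 1.00 mM | 0.50 mM |  | 20 min |

| run | time / min | right-handed substrate / % | left-handed substrate / % | left-handed product / % |
|---|---|---|---|---|
| grey | 1.00 | 49.5 | 48.3 | 2.5 |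
| grey | 1.33 | 48.2 | 47.3 | 3.1 |
| grey | 2.00 | 46.6 | 47.5 | 5.6 |
| grey | 3.00 | 45.9 | 46.0 | 7.2 |
| grey | 5.00 | 43.0 | 43.2 | 12.2 |
| grey | 8.00 | 40.3 | 40.3 | 17.9 |
| grey | 12.0 | 36.5 | 36.6 | 24.9 |
| blue | 0.667 | 48.8 | 47.2 | 3.7 |
| blue | 2.00 | 46.9 | 45.8 | 8.0 |
| blue | 3.00 | 43.5 | 42.5 | 10.9 |
| blue | 5.00 | 41.4 | 40.3 | 17.9 |
| blue | 8.00 | 37.1 | 36.3 | 24.7 |
| blue | 10.0 | 35.3 | 34.2 | 29.5 |
| blue | 12.0 | 32.7 | 33.0 | 33.8 |

(each reading ± 0.5 percentage points)

- whether the excess of right-handed substrate over left-handed substrate among what is left of the two reaches 98 % by 20 min (no / yes)
- the highest excess of right-handed substrate over left-handed substrate among what is left of the two up to 20 min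

- free catalyst is single-handed; left-handed substrate and right-handed substrate are mirror images of each other, charged as a racemate, each of them at the stated concentration
- reactions considered so far: free catalyst + left-handed substrate <-> catalyst intermediate A; free catalyst + right-handed substrate <-> catalyst intermediate B; partner + catalyst intermediate A -> free catalyst + left-handed product; partner + catalyst intermediate B -> free catalyst + right-handed product; partner + protic impurity -> quenched reagent; left-handed substrate <-> right-handed substrate; free catalyst <-> dormant form

In both runs the two substrates fall together while left-handed product grows, so capture takes left-handed substrate and interconversion refills it, a dynamic kinetic resolution. The blue run up to 5.00 min gains product at 0.0358 min⁻¹ of the charge, and its mean gap, c(right-handed substrate) minus c(left-handed substrate), reads 1.2 percentage points, give or take 0.35 points. A steady gap means capture widens it as fast as interconversion closes it, so capture over gap gives 2.98 min⁻¹: the levelling rate, the rate constant with which a gap between the substrates closes. The grey run up to 5.00 min reads a mean gap of 0.18 points, below the 0.82 points this rate gives it, so our levelling rate may stand low and our excess high.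

Now the flask in slow motion. In the first instants of the flask we expect the gap to open, and we reckon about 0.233 min for it to get halfway. Product gain went up 1.47 times from grey to blue as catalyst went up 1.52 times, so we scale capture to 0.0471 min⁻¹ and the gap to 1.6 points of the charge. Going round once more, we reckon that by 2.00 min about 90.6 % of the charge is left in the flask, which makes our estimate of the excess 1.74 %. Later, capture and what is left both shrink, so we expect an excess of this size, far short of the level asked.

The forecast answers no with a top of 1.5 %, holding that “the excess peaks early”. The simulation gives no and a top of 1.65 %.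

    free catalyst + left-handed substrate ⇌ catalyst intermediate A (K = 140 M⁻¹, k = 92.0 M⁻¹ s⁻¹)
    free catalyst + right-handed substrate ⇌ catalyst intermediate B (K = 24.0 M⁻¹, k = 280 M⁻¹ s⁻¹)
    partner + catalyst intermediate A → free catalyst + left-handed product (k = 5.90 M⁻¹ s⁻¹)
    partner + catalyst intermediate B → free catalyst + right-handed product (k = 0.820 M⁻¹ s⁻¹)
    partner + protic impurity → quenched reagent (k = 3.00 M⁻¹ s⁻¹)
    left-handed substrate ⇌ right-handed substrate (k = 0.0270 s⁻¹)
    free catalyst ⇌ dormant form (K = 0.360, k = 0.00850 s⁻¹)

The relaxation half-life of the two substrates by interconversion alone, 0.214 min, is short against the 20 min of this flask, and at 20.0 min left-handed substrate stands at 23.8 % beside 24.2 % of right-handed. Our levelling rate, with this flask's product gain from 2.00 min to 10.0 min and the mean of what is left over that span, gives a mean excess over that span of 1.37 %. For the neighbour charged with 2.0 mM of free catalyst, the blue capture scaled by catalyst and divided by the levelling rate is a rough gap of 6.3 points of the charge, reckoned for the start and not an excess among what is left, and the top excess stored for that neighbour is 6.39 %, still far below 98 %.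

The earlier runs and the new flask were generated by integration for substances that don't exist, noise included.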